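Start from the easiest step, the last one, where target and isomer of the product simply run to and fro, and keep the whole flask in view:

    substrate + enzyme → target + enzyme, rate k1*[substrate]*[enzyme]/(1 + ([substrate]/Km1)) (Km1 = 0.0896 mM, k1 = 3.78 × 10⁶ L mol⁻¹ s⁻¹)
    substrate + target ⇌ idle adduct, settled at all times (K2 = 2880 L mol⁻¹)
    target ⇌ isomer of the product (K3 = 0.79, k3 = 0.120 s⁻¹)

substrate 0.50 mM (fed, over 1.5 s); enzyme 0.25 µM; time 50 min

- a species is counted by the substrate in it: one idle adduct counts as two
- amounts and yields of target count idle adduct too
- in an amount of target, one idle adduct counts as one target
- the reaction counts as stopped when no species that holds the substrate changes by six tenths of a point or more over the second half of the time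
- run time (flask): 50 min

- which holds at 50 min: what has brought the reaction to rest, or that it has not come to rest (it is still moving / forward and back rates have come level / all of the substrate has reacted)
- part of the substrate gone at 50 min
- the target standing at 50 min, as a percentage of the substrate charged

Divide the forward rate of that last step by its backward rate, and at level rates both the rate constant and the time drop out, leaving c_isomer/c_target = 0.79, so you carry one quantity: the part of the substrate passed through the enzyme that stands as target once that step is level, the balance share 55.9%, a case of thermodynamic control. That step levels fast enough to count on, with a relaxation half-life of 2.55 s, far shorter than the 50 min of the flask.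

From above, each idle adduct adds one target for two of the charge, a share of 0.5, which is less than the balance share, and free substrate adds no target, so target at 50 min cannot stand above 55.9%.

From below, the danger is unreacted substrate. The enzyme gives 0.945 s⁻¹ at low substrate and, at saturation, passes the charge in 5.91 s, while the adduct holds back free substrate by at most a factor 2.44, since free target cannot exceed the charge. Saturation slows the enzyme by at most a factor 6.58, so with both brakes at their fullest together the lifetime of unreacted substrate, free or in the adduct, stays below 17.0 s, and 50 min is about 176 such lifetimes, so the lower bound rises onto the upper one at 55.9%.

The forecast, all of the substrate has reacted with 100% gone and 55.9% target, stands where the bracket closes; its ground was that “the idle adduct simply falls apart as free substrate runs out”.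

The simulation gives all of the substrate has reacted, with 100% gone and 55.9% target.

Take the neighbouring flask, charged with 1.2 mM of substrate and read at the same time. The balance share holds no concentration, so you carry 55.9% over to it, and the neighbouring flask's bound on the lifetime, with both brakes reckoned at its own charge, grows to 67.9 s, still far shorter than 50 min, which gives 0.671 mM of target. The neighbouring flask stands at 55.9% target beside 44.1% isomer of the product, with 0% of its substrate left.

The numbers were chosen freely; the result is computed.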